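**Strategy.** The ketone carbon C3, chain carbons C2 and C1, ring carbons C1' and C2' of the 2,4-dihydroxy-3-methoxyphenyl ring (ring B) and the 2'-hydroxyl oxygen make up a latent six-membered ring. The ring B half of the target is therefore a ring-opened aryl lactone, 7-hydroxy-8-methoxy-3,4-dihydrocoumarin, made in one step from symmetrical 2-methoxyresorcinol and acrylic acid. Everything rests on the C3–C4 disconnection. One addition of 4-(4-methoxyphenyl)butylmagnesium bromide to the lactone carbonyl forms this bond, fixes the ketone oxidation level and, when the cyclic hemiketal opens on work-up, releases the 2'-hydroxyl. The lactone serves at once as acyl donor and as phenol protecting group.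

Key step: step 3

Remark: the target has no stereocentre and is taken as the open keto-phenol, which interconverts with its cyclic hemiketal (2-chromanol) form by ring-chain tautomerism; 1-(4-bromobutyl)-4-methoxybenzene is taken as a catalogue compound.

Step 1
Reactants: 1 2-methoxybenzene-1,3-diol (2-methoxyresorcinol); 2 acrylic acid
Product: 3 7-hydroxy-8-methoxy-3,4-dihydro-2H-chromen-2-one
Conditions: Amberlyst-15, toluene, reflux, Dean–Stark (1 in 1.5-fold excess)
Reagents that add atoms: none
Why: Acid-catalysed Friedel–Crafts hydroarylation of acrylic acid at C4 of 1 (ortho and para to the two hydroxyls, C4 and C6 being equivalent by symmetry) followed by lactonisation with the neighbouring hydroxyl (Pechmann-type hydroarylation–lactonisation) should give the dihydrocoumarin as a single regioisomer.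

Step 2
Reactants: 4 1-(4-bromobutyl)-4-methoxybenzene
Product: 5 [4-(4-methoxyphenyl)butyl]magnesium bromide (titrated THF solution, used directly in step 3)
Conditions: Mg turnings, cat. I2, THF, 25–45 °C, slow addition of 4
Reagents that add atoms: magnesium, [Mg]
Why: Grignard reagent formation by insertion of magnesium into the primary C–Br bond should proceed cleanly, since the aryl methyl ether and the saturated chain are inert and slow addition limits Wurtz coupling.

Step 3
Reactants: 3 7-hydroxy-8-methoxy-3,4-dihydro-2H-chromen-2-one; 5 [4-(4-methoxyphenyl)butyl]magnesium bromide
Product: 8 1-(2,4-dihydroxy-3-methoxyphenyl)-7-(4-methoxyphenyl)heptan-3-one, via chloromagnesium phenoxide 6 (not isolated), via hemiketal magnesium alkoxide 7 (not isolated)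
Conditions: 3, t-BuMgCl (1.0 equiv), THF, −78 °C; then 5 (1.1 equiv), −78 to −30 °C; then sat. aq NH4Cl, 1 M HCl to pH 4, 0 °C
Reagents that add atoms: none
Why: t-BuMgCl first removes the acidic 7-OH proton of 3 to give the spectator phenoxide 6, so that none of 5 is spent as a base; the primary alkyl Grignard 5 then adds to the lactone carbonyl (an aryl ester, more electrophilic than an alkyl ester) and forms the C3–C4 bond as the six-membered cyclic hemiketal magnesium alkoxide 7. The closest known reaction type is the single addition of Grignard or organolithium reagents to 3,4-dihydrocoumarins and other lactones at low temperature to give lactols, a nucleophilic acyl substitution arrested at the tetrahedral stage. No ring is closed and no stereocentre survives: the hemiketal carbon of 7 forms as a racemate and becomes the sp2 ketone carbon when the 2-chromanol opens to the keto-phenol after protonation. The selectivity needed is single against double addition; it should be secured because the aryloxide leaving group stays tethered in the ring of 7 and its expulsion would create a doubly charged resorcinolate, so the ketone is unmasked only in the aqueous quench when no organometallic remains. Low temperature and a near-stoichiometric charge of 5 add further margin, the mild acidic quench avoids dehydration of the hemiketal to a chromene, and both aryl methyl ethers are inert.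

**Compound list**

1 | 2-methoxybenzene-1,3-diol (2-methoxyresorcinol) | COc1c(O)cccc1O | starting material
2 | acrylic acid (prop-2-enoic acid) | C=CC(=O)O | starting material
3 | 7-hydroxy-8-methoxy-3,4-dihydro-2H-chromen-2-one | COc1c(O)ccc2CCC(=O)Oc12 | intermediate
4 | 1-(4-bromobutyl)-4-methoxybenzene | COc1ccc(CCCCBr)cc1 | starting material
5 | [4-(4-methoxyphenyl)butyl]magnesium bromide | COc1ccc(CCCC[Mg]Br)cc1 | intermediate
6 | chloromagnesium 8-methoxy-2-oxo-3,4-dihydro-2H-chromen-7-olate | COc1c(O[Mg]Cl)ccc2CCC(=O)Oc12 | intermediate
7 | 2-O-bromomagnesium 7-O-chloromagnesium salt of 8-methoxy-2-[4-(4-methoxyphenyl)butyl]chromane-2,7-diol (cyclic hemiketal alkoxide, racemic at C2) | COc1ccc(CCCCC2(O[Mg]Br)CCc3ccc(O[Mg]Cl)c(OC)c3O2)cc1 | intermediate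
8 | 1-(2,4-dihydroxy-3-methoxyphenyl)-7-(4-methoxyphenyl)heptan-3-one | COc1ccc(CCCCC(=O)CCc2ccc(O)c(OC)c2O)cc1 | target

**Total step count:** 3
**Longest linear sequence:** 2 steps (1 → 3 → 8, or 4 → 5 → 8)

**Steps most likely to fail**

Step 3. The tetrahedral intermediate may collapse early to the ketone, which would then take up a second equivalent of the Grignard reagent, or the lactone may be enolised and returned unchanged. The fallback sets out from 3. Aminolysis of the lactone with MeNHOMe·HCl and AlMe3 (CH2Cl2, 0 °C to room temperature) should give N-methoxy-N-methyl-3-(2,4-dihydroxy-3-methoxyphenyl)propanamide F1. After deprotonation of both phenols with t-BuMgCl (2 equiv), addition of 5 in THF at 0 °C passes through the five-membered N-methoxy magnesium chelate, which cannot collapse before the quench. The fallback comes back to the route at 8.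

Step 1. O-acylation followed by Fries-type C-acylation may lead towards chromanone-type products, a second annulation may occur at the remaining activated position, or acrylic acid may oligomerise. The fallback sets out from 1. ZnCl2-mediated condensation with ethyl propiolate (dioxane, 100 °C; hydroarylation of the alkyne and lactonisation, a Pechmann-type coumarin synthesis) should give 7-hydroxy-8-methoxy-2H-chromen-2-one F2, whose aromatic pyranone ring resists a second annulation. Hydrogenation of its C3–C4 double bond (H2, 10% Pd/C, EtOAc) comes back to the route at 3.

Step 2. Wurtz-type homocoupling at the magnesium surface or sluggish initiation may erode the Grignard titre. The fallback sets out from 4. A Finkelstein exchange (NaI, acetone, reflux) should give 1-(4-iodobutyl)-4-methoxybenzene F3. Iodine–lithium exchange (t-BuLi, 2.1 equiv, Et2O–pentane, −78 °C) should give [4-(4-methoxyphenyl)butyl]lithium F4 without radical coupling. Transmetalation with MgBr2·OEt2 comes back to the route at 5.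

**Further compounds**

F1 | step 3 | N-methoxy-N-methyl-3-(2,4-dihydroxy-3-methoxyphenyl)propanamide | CON(C)C(=O)CCc1ccc(O)c(OC)c1O
F2 | step 1 | 7-hydroxy-8-methoxy-2H-chromen-2-one | COc1c(O)ccc2ccc(=O)oc12
F3 | step 2 | 1-(4-iodobutyl)-4-methoxybenzene | COc1ccc(CCCCI)cc1
F4 | step 2 | [4-(4-methoxyphenyl)butyl]lithium | COc1ccc(CCCC[Li])cc1
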